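**Plan**
- Retrosynthesis: ring C of flavone 1 is opened at O1–C2 and C2–C3, giving a 2-hydroxydeoxybenzoin and 4-methoxybenzoyl chloride. Ring A of flavone 1 is then cut at O1–C8a and C4–C4a, giving 3,5-dimethoxybenzyne and the 6-acetic acid of tri-O-benzylapigenin (flavone 2).
- Enabling feature: in ring A of flavone 1 the ring oxygen (on C8a) and the acyl carbon C4 (on C4a) sit on adjacent carbons, with C4a next to the oxygenated C5. A 3-alkoxyaryne delivers exactly this pattern when it inserts into the acyl C–O bond of a carboxylic acid.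
- Forward: the silylaryl triflate is made from 3,5-dimethoxyphenol. The C6 side chain of apigenin is installed by Claisen rearrangement of the 5-O-allyl ether and oxidised to the acid. The aryne insertion joins the two halves without closing a ring. Aroylation, acyl shift and cyclodehydration then close ring C of flavone 1, and BCl3 frees the phenols.
- Stereochemistry: there is no stereocentre, so nothing has to be set.

Key step: step 10

Remark: the SMILES gives no descriptor for the hindered 3–6 biaryl axis, so the target is treated as stereochemically undefined (racemic if the axis is stable); apigenin is taken as a commercial bulk flavone.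

**Route**

Step 1
Reactants: 1 3,5-dimethoxyphenol
Product: 2 2-bromo-3,5-dimethoxyphenol
Conditions: NBS (1 equiv), CH2Cl2, −78 °C → rt
Reagents that add atoms: N-bromosuccinimide, O=C1CCC(=O)N1Br
Why: Electrophilic aromatic bromination of the highly activated ring with one equivalent of NBS at low temperature should go ortho to the free hydroxyl (the strongest activator, able to hydrogen-bond to the reagent), and any para isomer can be removed by chromatography.

Step 2
Reactants: 2 2-bromo-3,5-dimethoxyphenol
Product: 3 (2-bromo-3,5-dimethoxyphenoxy)trimethylsilane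
Conditions: HMDS, THF, 70 °C
Reagents that add atoms: hexamethyldisilazane, C[Si](C)(C)N[Si](C)(C)C
Why: O-Silylation of a phenol by silyl transfer from HMDS, driven by loss of ammonia, needs no further base and gives a product pure enough after evaporation.

Step 3
Reactants: 3 (2-bromo-3,5-dimethoxyphenoxy)trimethylsilane
Product: 5 3,5-dimethoxy-2-(trimethylsilyl)phenyl trifluoromethanesulfonate, via lithium 3,5-dimethoxy-2-(trimethylsilyl)phenoxide 4 (not isolated)
Conditions: n-BuLi, THF, −100 °C; then Tf2O, −100 → −78 °C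
Reagents that add atoms: trifluoromethanesulfonic anhydride, O=S(=O)(OS(=O)(=O)C(F)(F)F)C(F)(F)F
Why: Bromine–lithium exchange is followed by a retro-Brook rearrangement (1,3 O→C silyl shift) to the ortho-silyl lithium phenoxide, which is triflated in the same flask, the standard entry to ortho-silylaryl triflates.

Step 4
Reactants: 6 apigenin (5,7-dihydroxy-2-(4-hydroxyphenyl)-4H-chromen-4-one)
Product: 7 7-(benzyloxy)-2-[4-(benzyloxy)phenyl]-5-hydroxy-4H-chromen-4-one
Conditions: BnBr (2.2 equiv), K2CO3, DMF, rt
Reagents that add atoms: benzyl bromide, BrCc1ccccc1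
Why: Williamson etherification takes the acidic 7- and 4'-hydroxyls, while the 5-hydroxyl, hydrogen-bonded to the chromone carbonyl, is left untouched under mild conditions.

Step 5
Reactants: 7 7-(benzyloxy)-2-[4-(benzyloxy)phenyl]-5-hydroxy-4H-chromen-4-one
Product: 8 5-(allyloxy)-7-(benzyloxy)-2-[4-(benzyloxy)phenyl]-4H-chromen-4-one
Conditions: allyl bromide (excess), K2CO3, DMF, 60 °C
Reagents that add atoms: allyl bromide, C=CCBr
Why: Williamson etherification of the chelated 5-hydroxyl succeeds with a reactive allylic halide in a dipolar aprotic solvent with gentle heating.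

Step 6
Reactants: 8 5-(allyloxy)-7-(benzyloxy)-2-[4-(benzyloxy)phenyl]-4H-chromen-4-one
Product: 9 6-allyl-7-(benzyloxy)-2-[4-(benzyloxy)phenyl]-5-hydroxy-4H-chromen-4-one
Conditions: N,N-diethylaniline, 200 °C
Reagents that add atoms: none
Why: Aromatic Claisen rearrangement ([3,3]-sigmatropic shift) can only deliver the allyl group to C6, because the other ortho position of O5 is the ring-fusion carbon C4a, and enolisation to the chelated 5-hydroxyflavone makes it irreversible.

Step 7
Reactants: 9 6-allyl-7-(benzyloxy)-2-[4-(benzyloxy)phenyl]-5-hydroxy-4H-chromen-4-one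
Product: 10 6-allyl-5,7-bis(benzyloxy)-2-[4-(benzyloxy)phenyl]-4H-chromen-4-one
Conditions: BnBr (excess), K2CO3, DMF, 80 °C
Reagents that add atoms: benzyl bromide, BrCc1ccccc1
Why: Williamson etherification under forcing conditions caps the last phenol, so that the acid later offers the aryne only one nucleophilic site.

Step 8
Reactants: 10 6-allyl-5,7-bis(benzyloxy)-2-[4-(benzyloxy)phenyl]-4H-chromen-4-one
Product: 11 2-{5,7-bis(benzyloxy)-2-[4-(benzyloxy)phenyl]-4-oxo-4H-chromen-6-yl}acetaldehyde
Conditions: OsO4 (cat.), NaIO4, 2,6-lutidine, dioxane–H2O, rt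
Reagents that add atoms: osmium tetroxide, O=[Os](=O)(=O)=O (its oxo oxygen becomes the aldehyde oxygen and is restored by the co-oxidant); sodium periodate, [Na+].[O-]I(=O)(=O)=O
Why: Lemieux–Johnson cleavage (dihydroxylation, then periodate glycol fission) acts on the electron-rich terminal alkene far faster than on the conjugated, electron-poor C2=C3 bond of the chromone.

Step 9
Reactants: 11 2-{5,7-bis(benzyloxy)-2-[4-(benzyloxy)phenyl]-4-oxo-4H-chromen-6-yl}acetaldehyde
Product: 12 2-{5,7-bis(benzyloxy)-2-[4-(benzyloxy)phenyl]-4-oxo-4H-chromen-6-yl}acetic acid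
Conditions: NaClO2, NaH2PO4, 2-methyl-2-butene, t-BuOH–THF–H2O, rt
Reagents that add atoms: sodium chlorite, [Na+].[O-]Cl=O
Why: Pinnick oxidation converts the aldehyde to the acid under buffered conditions, with the alkene scavenger removing hypochlorous acid before it can chlorinate the electron-rich rings.

Step 10
Reactants: 5 3,5-dimethoxy-2-(trimethylsilyl)phenyl trifluoromethanesulfonate; 12 2-{5,7-bis(benzyloxy)-2-[4-(benzyloxy)phenyl]-4-oxo-4H-chromen-6-yl}acetic acid
Product: 14 1-(2-hydroxy-4,6-dimethoxyphenyl)-2-{5,7-bis(benzyloxy)-2-[4-(benzyloxy)phenyl]-4-oxo-4H-chromen-6-yl}ethan-1-one, via 3,5-dimethoxybenzyne 13 (not isolated)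
Conditions: 5 (1.5 equiv), CsF (4 equiv), THF (high dilution), 125 °C, sealed tube
Reagents that add atoms: none
Why: CsF turns 12 into its cesium carboxylate and removes the silyl group of 5, so that loss of triflate gives aryne 13; the carboxylate oxygen adds to the aryne carbon remote from the flanking methoxy group, and the aryl anion formed beside that methoxy group attacks the new ester carbonyl through a four-membered transition state, the strained adduct opening at once to the ketone phenoxide. The net result is insertion of the aryne into the acyl C–O bond, the known fluoride-induced reaction of silylaryl triflates with carboxylic acids that gives ortho-hydroxyaryl ketones (an aryne-triggered anionic Fries-type acyl shift). No ring is closed in the product and no stereocentre is formed. The step needs regiocontrol, and the methoxy group next to the triple bond supplies it: its inductive pull and the distortion it imposes on the aryne send the nucleophile to the distal carbon and leave the charge on the proximal one, so oxygen ends at the future C8a and the acyl carbon at C4a, between the C5 and C8a oxygens. Chemoselectivity rests on 12 having no other nucleophilic heteroatom (all three phenols are benzylated), and high temperature with high dilution favours the intramolecular acyl transfer over protonation of the aryl anion to the simple aryl ester.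

Step 11
Reactants: 14 1-(2-hydroxy-4,6-dimethoxyphenyl)-2-{5,7-bis(benzyloxy)-2-[4-(benzyloxy)phenyl]-4-oxo-4H-chromen-6-yl}ethan-1-one; 15 4-methoxybenzoyl chloride
Product: 18 5,7-bis(benzyloxy)-2-[4-(benzyloxy)phenyl]-6-[5,7-dimethoxy-2-(4-methoxyphenyl)-4-oxo-4H-chromen-3-yl]-4H-chromen-4-one, via aryl 4-methoxybenzoate 16 (not isolated), via 2-aryl-1,3-diketone 17 (not isolated)
Conditions: DBU, pyridine, rt then 100 °C
Reagents that add atoms: none
Why: O-Aroylation of the phenol, Baker–Venkataraman acyl shift to the doubly activated benzylic carbon and cyclodehydration of the resulting 2-aryl-1,3-diketone follow one another in one pot, the established way from 2-hydroxydeoxybenzoins to 2,3-diarylchromones.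

Step 12
Reactants: 18 5,7-bis(benzyloxy)-2-[4-(benzyloxy)phenyl]-6-[5,7-dimethoxy-2-(4-methoxyphenyl)-4-oxo-4H-chromen-3-yl]-4H-chromen-4-one
Product: 19 5,7-dihydroxy-6-[5-hydroxy-7-methoxy-2-(4-methoxyphenyl)-4-oxo-4H-chromen-3-yl]-2-(4-hydroxyphenyl)-4H-chromen-4-one
Conditions: BCl3 (excess), pentamethylbenzene, CH2Cl2, −78 → 0 °C; then MeOH, aq. NaHCO3
Reagents that add atoms: none
Why: BCl3 cleaves the three aryl benzyl ethers at low temperature (pentamethylbenzene traps the benzyl cation by Friedel–Crafts alkylation) and removes the methyl ether peri to the chromone carbonyl through a six-membered boron chelate, whereas the non-chelated 7- and 4'-methyl ethers should survive at or below 0 °C.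

**Compound list**

1 | 3,5-dimethoxyphenol | COc1cc(O)cc(OC)c1 | starting material
2 | 2-bromo-3,5-dimethoxyphenol | COc1cc(O)c(Br)c(OC)c1 | intermediate
3 | (2-bromo-3,5-dimethoxyphenoxy)trimethylsilane | COc1cc(O[Si](C)(C)C)c(Br)c(OC)c1 | intermediate
4 | lithium 3,5-dimethoxy-2-(trimethylsilyl)phenoxide (not isolated) | [Li+].[O-]c1cc(OC)cc(OC)c1[Si](C)(C)C | intermediate
5 | 3,5-dimethoxy-2-(trimethylsilyl)phenyl trifluoromethanesulfonate | COc1cc(OC)c([Si](C)(C)C)c(OS(=O)(=O)C(F)(F)F)c1 | intermediate
6 | apigenin, 5,7-dihydroxy-2-(4-hydroxyphenyl)-4H-chromen-4-one | Oc1ccc(cc1)-c1cc(=O)c2c(O)cc(O)cc2o1 | starting material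
7 | 7-(benzyloxy)-2-[4-(benzyloxy)phenyl]-5-hydroxy-4H-chromen-4-one | Oc1cc(OCc2ccccc2)cc2oc(-c3ccc(OCc4ccccc4)cc3)cc(=O)c12 | intermediate
8 | 5-(allyloxy)-7-(benzyloxy)-2-[4-(benzyloxy)phenyl]-4H-chromen-4-one | C=CCOc1cc(OCc2ccccc2)cc2oc(-c3ccc(OCc4ccccc4)cc3)cc(=O)c12 | intermediate
9 | 6-allyl-7-(benzyloxy)-2-[4-(benzyloxy)phenyl]-5-hydroxy-4H-chromen-4-one | C=CCc1c(OCc2ccccc2)cc2oc(-c3ccc(OCc4ccccc4)cc3)cc(=O)c2c1O | intermediate
10 | 6-allyl-5,7-bis(benzyloxy)-2-[4-(benzyloxy)phenyl]-4H-chromen-4-one | C=CCc1c(OCc2ccccc2)cc2oc(-c3ccc(OCc4ccccc4)cc3)cc(=O)c2c1OCc1ccccc1 | intermediate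
11 | 2-{5,7-bis(benzyloxy)-2-[4-(benzyloxy)phenyl]-4-oxo-4H-chromen-6-yl}acetaldehyde | O=CCc1c(OCc2ccccc2)cc2oc(-c3ccc(OCc4ccccc4)cc3)cc(=O)c2c1OCc1ccccc1 | intermediate
12 | 2-{5,7-bis(benzyloxy)-2-[4-(benzyloxy)phenyl]-4-oxo-4H-chromen-6-yl}acetic acid | OC(=O)Cc1c(OCc2ccccc2)cc2oc(-c3ccc(OCc4ccccc4)cc3)cc(=O)c2c1OCc1ccccc1 | intermediate
13 | 3,5-dimethoxybenzyne (not isolated) | COC1=CC#CC(OC)=C1 | intermediate
14 | 1-(2-hydroxy-4,6-dimethoxyphenyl)-2-{5,7-bis(benzyloxy)-2-[4-(benzyloxy)phenyl]-4-oxo-4H-chromen-6-yl}ethan-1-one | COc1cc(O)c(C(=O)Cc2c(OCc3ccccc3)cc3oc(-c4ccc(OCc5ccccc5)cc4)cc(=O)c3c2OCc2ccccc2)c(OC)c1 | intermediate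
15 | 4-methoxybenzoyl chloride | COc1ccc(cc1)C(Cl)=O | starting material
16 | 3,5-dimethoxy-2-(2-{5,7-bis(benzyloxy)-2-[4-(benzyloxy)phenyl]-4-oxo-4H-chromen-6-yl}acetyl)phenyl 4-methoxybenzoate (not isolated) | COc1ccc(cc1)C(=O)Oc1cc(OC)cc(OC)c1C(=O)Cc1c(OCc2ccccc2)cc2oc(-c3ccc(OCc4ccccc4)cc3)cc(=O)c2c1OCc1ccccc1 | intermediate
17 | 1-(2-hydroxy-4,6-dimethoxyphenyl)-3-(4-methoxyphenyl)-2-{5,7-bis(benzyloxy)-2-[4-(benzyloxy)phenyl]-4-oxo-4H-chromen-6-yl}propane-1,3-dione (racemic, enolisable; not isolated) | COc1ccc(cc1)C(=O)C(C(=O)c1c(O)cc(OC)cc1OC)c1c(OCc2ccccc2)cc2oc(-c3ccc(OCc4ccccc4)cc3)cc(=O)c2c1OCc1ccccc1 | intermediate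
18 | 5,7-bis(benzyloxy)-2-[4-(benzyloxy)phenyl]-6-[5,7-dimethoxy-2-(4-methoxyphenyl)-4-oxo-4H-chromen-3-yl]-4H-chromen-4-one | COc1ccc(-c2oc3cc(OC)cc(OC)c3c(=O)c2-c2c(OCc3ccccc3)cc3oc(-c4ccc(OCc5ccccc5)cc4)cc(=O)c3c2OCc2ccccc2)cc1 | intermediate
19 | 5,7-dihydroxy-6-[5-hydroxy-7-methoxy-2-(4-methoxyphenyl)-4-oxo-4H-chromen-3-yl]-2-(4-hydroxyphenyl)-4H-chromen-4-one (CNP0273448.0) | COc1ccc(-c2oc3cc(OC)cc(O)c3c(=O)c2-c2c(O)cc3oc(-c4ccc(O)cc4)cc(=O)c3c2O)cc1 | target

**Step count and risks**

Total step count: 12 (steps 1–3 to the aryne precursor, steps 4–9 to the acid, steps 10–12 after the union).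
Longest linear sequence: 9 steps (6 → 7 → 8 → 9 → 10 → 11 → 12 → 14 → 18 → 19, steps 4–12).

Steps most likely to fail:

1. Step 10. The aryl anion formed after carboxylate addition may be protonated (by the acid, by the benzylic CH2 or by adventitious water) before it transfers the acyl group, so the reaction would stop at the aryl ester; the phenoxide product may also be arylated by excess aryne. Fallback, setting out from 2 and 12 and returning at 14: the acid 12 is esterified with bromophenol 2 (EDC·HCl, DMAP, CH2Cl2) to give 2-bromo-3,5-dimethoxyphenyl 2-{5,7-bis(benzyloxy)-2-[4-(benzyloxy)phenyl]-4-oxo-4H-chromen-6-yl}acetate F1. Treatment of F1 with n-BuLi in THF at −100 °C brings about bromine–lithium exchange, and the ortho-lithiated aryl ester undergoes the known anionic Fries-type 1,3 O→C acyl shift. This is the same aryl anion as in the aryne pathway, but generated cold and without a proton source, and aqueous work-up should deliver 14.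

2. Step 11. The acyl shift has to build a carbon bearing two aroyl groups and a di-ortho-substituted aryl group, so the sequence may stall at ester 16 or revert by de-aroylation instead of cyclising. Fallback, setting out from 14 and returning at 18: condensation of 14 with 4-methoxybenzaldehyde (piperidine, EtOH, reflux; Knoevenagel condensation followed by oxa-Michael ring closure) should give 5,7-bis(benzyloxy)-2-[4-(benzyloxy)phenyl]-6-[5,7-dimethoxy-2-(4-methoxyphenyl)-4-oxochroman-3-yl]-4H-chromen-4-one F2. Its two stereocentres are of no consequence, because dehydrogenation with DDQ in dioxane at reflux removes both and gives 18.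

3. Step 12. One Lewis acid has to do two jobs: partial loss of the non-chelated 7- or 4'-methyl ether, incomplete cleavage of the hindered chelated methyl ether, or re-benzylation of the very electron-rich phloroglucinol rings by escaped benzyl cation may erode the outcome. Fallback, setting out from 18 and returning at 19: the benzyl ethers are first removed reductively (H2, Pd/C, THF–MeOH, rt) to give 5,7-dihydroxy-2-(4-hydroxyphenyl)-6-[5,7-dimethoxy-2-(4-methoxyphenyl)-4-oxo-4H-chromen-3-yl]-4H-chromen-4-one F3. The single chelated 5-methyl ether of F3 is then cleaved on its own with BCl3 in CH2Cl2 at 0 °C, now without any benzyl cation in the flask, to give 19.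

**Further compounds**

F1 | step 10 | 2-bromo-3,5-dimethoxyphenyl 2-{5,7-bis(benzyloxy)-2-[4-(benzyloxy)phenyl]-4-oxo-4H-chromen-6-yl}acetate | COc1cc(OC)c(Br)c(OC(=O)Cc2c(OCc3ccccc3)cc3oc(-c4ccc(OCc5ccccc5)cc4)cc(=O)c3c2OCc2ccccc2)c1
F2 | step 11 | 5,7-bis(benzyloxy)-2-[4-(benzyloxy)phenyl]-6-[5,7-dimethoxy-2-(4-methoxyphenyl)-4-oxochroman-3-yl]-4H-chromen-4-one (racemic, mixture of diastereomers accepted) | COc1ccc(cc1)C1Oc2cc(OC)cc(OC)c2C(=O)C1c1c(OCc2ccccc2)cc2oc(-c3ccc(OCc4ccccc4)cc3)cc(=O)c2c1OCc1ccccc1
F3 | step 12 | 5,7-dihydroxy-2-(4-hydroxyphenyl)-6-[5,7-dimethoxy-2-(4-methoxyphenyl)-4-oxo-4H-chromen-3-yl]-4H-chromen-4-one | COc1ccc(cc1)-c1oc2cc(OC)cc(OC)c2c(=O)c1-c1c(O)cc2oc(-c3ccc(O)cc3)cc(=O)c2c1O
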